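## Retrosynthetic overview

- **Feature:** ring B is a guaiacyl ring, with C4'–O para to C1' and C3'–OMe next to it. C1' and C6' map onto an ethynyl group on C2 of the chromone, and C2'–C5' map onto a 1,2-dimethoxy-3-silyloxybutadiene. Ring B can therefore be grown last, and 4'-OH is then its only free phenol.
- **Endgame:** the 4'-O–prenyl bond is made by Williamson etherification, then the 5- and 7-O-pivalates are removed by methanolysis.
- **Key disconnection:** C1'–C2' and C5'–C6', by [4+2] cycloaddition followed by loss of methanol and of the silyl group.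
- **Ethynyl group and ring C:** the ethynyl group comes from the C2–H chromone by zincation, iodination, Sonogashira coupling and desilylation. Ring C comes from an aryl methoxymethyl ketone plus one carbon. The future 5-O is masked as a methyl ether, so only the oxygen next to the ring A methoxy group can close, which fixes 8-OMe against 6-OMe.
- **Ring A:** it is bought as 2-methoxyresorcinol and gains its fourth oxygen by C5–H borylation and oxidation. Order of rings: A (bought), C (step 5), B (step 13).

Key step: step 13

Remark: the target has no stereocentre and no stereogenic double bond, so the only geometry to be controlled is that of the silyloxydiene.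

## Route

Step 1
Reactants: 1 2-methoxybenzene-1,3-diol (2-methoxyresorcinol)
Product: 2 2-methoxy-1,3-bis(methoxymethoxy)benzene
Conditions: MOMCl (2.5 equiv), iPr2NEt (3 equiv), CH2Cl2, 0 °C to rt
Reagents that add atoms: chloromethyl methyl ether, COCCl
Why: Williamson-type O-alkylation protects both phenols as acetals that carry no aromatic C–H to compete in step 2, direct the lithiation of step 4 and fall off under the acid of step 5.

Step 2
Reactants: 2 2-methoxy-1,3-bis(methoxymethoxy)benzene
Product: 4 4-methoxy-3,5-bis(methoxymethoxy)phenol, via pinacol boronate 3 (not isolated)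
Conditions: [Ir(OMe)(cod)]2 (1.5 mol %), dtbpy (3 mol %), B2pin2 (0.6 equiv), THF, 80 °C, sealed; then 30% H2O2, NaOH (1 equiv), THF/H2O, 0 °C to rt
Reagents that add atoms: bis(pinacolato)diboron, CC1(C)OB(OC1(C)C)B1OC(C)(C)C(C)(C)O1 (boryl group of 3); hydrogen peroxide, OO (phenol oxygen of 4)
Why: Sterically governed iridium-catalysed aromatic C–H borylation should pick C5–H, the only ring C–H without an ortho substituent, and boronate oxidation (aryl shift from boron to oxygen) then gives the phenol, as is usual for 1,2,3-trisubstituted arenes.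

Step 3
Reactants: 4 4-methoxy-3,5-bis(methoxymethoxy)phenol
Product: 5 2,5-dimethoxy-1,3-bis(methoxymethoxy)benzene
Conditions: MeI (1.5 equiv), K2CO3 (2 equiv), acetone, reflux
Reagents that add atoms: iodomethane, CI
Why: Williamson ether synthesis masks the future 5-oxygen as a methyl ether that withstands butyllithium and acid and cannot take part in the closure of ring C.

Step 4
Reactants: 5 2,5-dimethoxy-1,3-bis(methoxymethoxy)benzene; 6 N,2-dimethoxy-N-methylacetamide
Product: 9 1-[3,6-dimethoxy-2,4-bis(methoxymethoxy)phenyl]-2-methoxyethan-1-one, via aryllithium 7 (not isolated), via lithium hemiaminal adduct 8 (not isolated)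
Conditions: n-BuLi (1.15 equiv), THF, 0 °C; then 6 (1.2 equiv), −78 °C to 0 °C; then H2O
Reagents that add atoms: n-butyllithium, CCCC[Li] (lithium of 7 and 8 only)
Why: Directed ortho-metalation between OMOM and OMe can give only one aryllithium because the two open ring positions are equivalent by symmetry, and the Weinreb ketone synthesis stops at the ketone because the chelated tetrahedral adduct survives until the quench.

Step 5
Reactants: 9 1-[3,6-dimethoxy-2,4-bis(methoxymethoxy)phenyl]-2-methoxyethan-1-one
Product: 11 7-hydroxy-3,5,8-trimethoxy-4H-chromen-4-one, via enaminone 10 (not isolated)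
Conditions: Me2NCH(OMe)2 (5 equiv), PhMe, 110 °C; concentrate; then 3 M HCl, MeOH, 60 °C
Reagents that add atoms: N,N-dimethylformamide dimethyl acetal, COC(OC)N(C)C
Why: Aminomethylenation of the activated CH2 followed by acid-induced acetal cleavage and addition–elimination cyclisation is the enaminone route to chromones, and because the other ortho oxygen is a methyl ether only the phenol flanked by the ring methoxy group can close, so the 8-methoxy isomer alone can form.

Step 6
Reactants: 11 7-hydroxy-3,5,8-trimethoxy-4H-chromen-4-one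
Product: 12 5,7-dihydroxy-3,8-dimethoxy-4H-chromen-4-one
Conditions: AlCl3 (anhydrous, 5 equiv), MeCN, 70 °C; then 2 M HCl, 60 °C
Reagents that add atoms: none
Why: Chelation-controlled Lewis acid ether cleavage, in which aluminium binds C4=O and the peri 5-OMe in a six-membered chelate, should remove this methyl group well before those at O-3 and O-8, as is established for 7-hydroxy-3,5,8-trimethoxyflavones.

Step 7
Reactants: 12 5,7-dihydroxy-3,8-dimethoxy-4H-chromen-4-one
Product: 13 3,8-dimethoxy-4-oxo-4H-chromene-5,7-diyl bis(2,2-dimethylpropanoate)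
Conditions: PivCl (3 equiv), Et3N (4 equiv), DMAP (0.2 equiv), CH2Cl2, 0 to 40 °C
Reagents that add atoms: pivaloyl chloride, CC(C)(C)C(=O)Cl
Why: DMAP-catalysed acylation esterifies both phenols, the chelated 5-OH included, and the pivalates tolerate zinc amide, palladium coupling, heat and dilute acid, draw electron density from ring A and leave by methanolysis at the end.

Step 8
Reactants: 13 3,8-dimethoxy-4-oxo-4H-chromene-5,7-diyl bis(2,2-dimethylpropanoate)
Product: 15 2-iodo-3,8-dimethoxy-4-oxo-4H-chromene-5,7-diyl bis(2,2-dimethylpropanoate), via chromon-2-ylzinc chloride 14 (not isolated)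
Conditions: TMPZnCl·LiCl (1.3 equiv), THF, 25 °C; then I2 (1.5 equiv), THF, 0 °C to rt
Reagents that add atoms: TMPZnCl·LiCl, CC1(C)CCCC(C)(C)N1[Zn]Cl.[Li+].[Cl-] (zinc and chlorine of 14 only); iodine, II
Why: Deprotonative zincation of chromones with this ester-tolerant zinc amide takes place at C2–H, the most acidic site (next to O1 and the 3-methoxy group, with C3 blocked), and iodinolysis of the C–Zn bond gives the iodide.

Step 9
Reactants: 15 2-iodo-3,8-dimethoxy-4-oxo-4H-chromene-5,7-diyl bis(2,2-dimethylpropanoate); 16 trimethylsilylacetylene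
Product: 17 3,8-dimethoxy-4-oxo-2-[(trimethylsilyl)ethynyl]-4H-chromene-5,7-diyl bis(2,2-dimethylpropanoate)
Conditions: 16 (1.5 equiv), PdCl2(PPh3)2 (3 mol %), CuI (6 mol %), Et3N (3 equiv), THF, rt
Reagents that add atoms: none
Why: Sonogashira coupling should run at room temperature because the electron-poor vinylogous acyl iodide adds readily to zerovalent palladium, and a tertiary amine base avoids displacement of iodide at C2.

Step 10
Reactants: 17 3,8-dimethoxy-4-oxo-2-[(trimethylsilyl)ethynyl]-4H-chromene-5,7-diyl bis(2,2-dimethylpropanoate)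
Product: 18 2-ethynyl-3,8-dimethoxy-4-oxo-4H-chromene-5,7-diyl bis(2,2-dimethylpropanoate)
Conditions: Bu4NF (1.1 equiv), AcOH (1.2 equiv), THF, 0 °C
Reagents that add atoms: none
Why: Fluoride-induced protodesilylation of the alkynylsilane is buffered with acetic acid, so the medium stays non-basic and the aryl pivalates and the electrophilic enyne are spared.

Step 11
Reactants: 19 methoxyacetone
Product: 21 (Z)-3,4-dimethoxybut-3-en-2-one, via sodium enolate 20 (not isolated)
Conditions: HCO2Me (1.5 equiv), NaOMe (1.05 equiv), Et2O, 0 °C to rt; evaporate; then Me2SO4 (1.05 equiv), DMF, 0 °C to rt; distil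
Reagents that add atoms: methyl formate, COC=O; sodium methoxide, C[O-].[Na+] (sodium of 20 only); dimethyl sulfate, COS(=O)(=O)OC
Why: Claisen formylation should occur at the methoxy-bearing methylene, which is more acidic than the methyl group, and the hard electrophile in a dissociating solvent should alkylate the enolate oxygen in its extended form, placing the new methoxy group trans to the acetyl group (the less crowded Z isomer).

Step 12
Reactants: 21 (Z)-3,4-dimethoxybut-3-en-2-one
Product: 22 (Z)-1,2-dimethoxy-3-(trimethylsilyloxy)buta-1,3-diene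
Conditions: TMSOTf (1.1 equiv), Et3N (1.5 equiv), Et2O, 0 °C; decant; distil under reduced pressure
Reagents that add atoms: trimethylsilyl trifluoromethanesulfonate, C[Si](C)(C)OS(=O)(=O)C(F)(F)F
Why: Soft enolisation and O-silylation (silyl enol ether formation) can involve only the methyl group, the one enolisable position, and leaves the enol ether geometry untouched.

Step 13
Reactants: 18 2-ethynyl-3,8-dimethoxy-4-oxo-4H-chromene-5,7-diyl bis(2,2-dimethylpropanoate); 22 (Z)-1,2-dimethoxy-3-(trimethylsilyloxy)buta-1,3-diene
Product: 25 2-(4-hydroxy-3-methoxyphenyl)-3,8-dimethoxy-4-oxo-4H-chromene-5,7-diyl bis(2,2-dimethylpropanoate), via cyclohexadiene cycloadduct 23 (not isolated), via aryl trimethylsilyl ether 24 (not isolated)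
Conditions: 22 (3 equiv), PhMe, 110 °C, sealed tube; then 1 M HCl, THF, 0 °C to rt
Reagents that add atoms: none
Why: Proposed new method: a thermal, concerted but asynchronous [4+2] cycloaddition is expected, in which the CH2 terminus of Z-diene 22 (largest HOMO coefficient, fed by the 1-methoxy and 3-silyloxy groups; the 1-methoxy group points outward in the s-cis form) bonds first to the terminal alkyne carbon of 18, the δ-electrophilic end of the C4=O–C3=C2–C≡C chain, forming C5'–C6', while the methoxy-bearing C1 bonds to the internal alkyne carbon, forming C1'–C2'. The closest known reaction type is the Diels–Alder reaction of 1-methoxy-3-silyloxybutadienes, 2-oxygenated ones included, with alkynyl ketones and propiolates, which gives para-acylphenols after loss of methanol; an ethynyl group activated only through the C2=C3 bond of a chromone has not been shown as the dienophile, hence the label, the excess of diene, the heating and the two electron-withdrawing pivaloyloxy groups on ring A. Ring B closes in the intermolecular six-membered [4+2] mode to give 1,4-cyclohexadiene 23, which should aromatise by 1,4-elimination of methanol (C2'–OMe and one C5'–H) to silyl ether 24, and dilute acid then cleaves the O–Si bond to free 4'-OH. The one stereocentre of 23 (C2') forms as a racemate and is erased on aromatisation, so nothing has to control it. The step needs regioselectivity (4'-O para to C1', 3'-OMe on the carbon between C2' and C4'), which the matched polarisation of the two partners secures, and chemoselectivity for the alkyne over C2=C3, which the full substitution of that double bond secures.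

Step 14
Reactants: 25 2-(4-hydroxy-3-methoxyphenyl)-3,8-dimethoxy-4-oxo-4H-chromene-5,7-diyl bis(2,2-dimethylpropanoate); 26 prenyl bromide (1-bromo-3-methylbut-2-ene)
Product: 27 2-{3-methoxy-4-[(3-methylbut-2-en-1-yl)oxy]phenyl}-3,8-dimethoxy-4-oxo-4H-chromene-5,7-diyl bis(2,2-dimethylpropanoate)
Conditions: 26 (1.2 equiv), K2CO3 (1.5 equiv), acetone, 40 °C
Reagents that add atoms: none
Why: Williamson ether synthesis (SN2 at the primary allylic bromide) has only one phenol to alkylate, and anhydrous carbonate leaves the hindered pivalates alone.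

Step 15
Reactants: 27 2-{3-methoxy-4-[(3-methylbut-2-en-1-yl)oxy]phenyl}-3,8-dimethoxy-4-oxo-4H-chromene-5,7-diyl bis(2,2-dimethylpropanoate)
Product: 28 5,7-dihydroxy-3,8,3'-trimethoxy-4'-prenyloxyflavone
Conditions: K2CO3 (3 equiv), MeOH/CH2Cl2, rt; then AcOH to neutrality
Reagents that add atoms: none
Why: Base-mediated transesterification (methanolysis) cleaves both aryl esters, while the methyl ethers, the flavone core and the acid-sensitive prenyl ether are inert to carbonate in methanol and to the mild acetic acid quench.

## Compound list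

1 | 2-methoxybenzene-1,3-diol (2-methoxyresorcinol) | COc1c(O)cccc1O | starting material
2 | 2-methoxy-1,3-bis(methoxymethoxy)benzene | COCOc1cccc(OCOC)c1OC | intermediate
3 | 2-[4-methoxy-3,5-bis(methoxymethoxy)phenyl]-4,4,5,5-tetramethyl-1,3,2-dioxaborolane | COCOc1cc(B2OC(C)(C)C(C)(C)O2)cc(OCOC)c1OC | intermediate
4 | 4-methoxy-3,5-bis(methoxymethoxy)phenol | COCOc1cc(O)cc(OCOC)c1OC | intermediate
5 | 2,5-dimethoxy-1,3-bis(methoxymethoxy)benzene | COCOc1cc(OC)cc(OCOC)c1OC | intermediate
6 | N,2-dimethoxy-N-methylacetamide | COCC(=O)N(C)OC | starting material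
7 | [3,6-dimethoxy-2,4-bis(methoxymethoxy)phenyl]lithium | [Li]c1c(OC)cc(OCOC)c(OC)c1OCOC | intermediate
8 | lithium 1-[3,6-dimethoxy-2,4-bis(methoxymethoxy)phenyl]-2-methoxy-1-[methoxy(methyl)amino]ethan-1-olate (racemic) | [Li+].COCC([O-])(N(C)OC)c1c(OC)cc(OCOC)c(OC)c1OCOC | intermediate
9 | 1-[3,6-dimethoxy-2,4-bis(methoxymethoxy)phenyl]-2-methoxyethan-1-one | COCC(=O)c1c(OC)cc(OCOC)c(OC)c1OCOC | intermediate
10 | (Z)-3-(dimethylamino)-1-[3,6-dimethoxy-2,4-bis(methoxymethoxy)phenyl]-2-methoxyprop-2-en-1-one | CN(C)/C=C(OC)/C(=O)c1c(OC)cc(OCOC)c(OC)c1OCOC | intermediate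
11 | 7-hydroxy-3,5,8-trimethoxy-4H-chromen-4-one | COc1coc2c(OC)c(O)cc(OC)c2c1=O | intermediate
12 | 5,7-dihydroxy-3,8-dimethoxy-4H-chromen-4-one | COc1coc2c(OC)c(O)cc(O)c2c1=O | intermediate
13 | 3,8-dimethoxy-4-oxo-4H-chromene-5,7-diyl bis(2,2-dimethylpropanoate) | COc1coc2c(OC)c(OC(=O)C(C)(C)C)cc(OC(=O)C(C)(C)C)c2c1=O | intermediate
14 | chloro[3,8-dimethoxy-4-oxo-5,7-bis(pivaloyloxy)-4H-chromen-2-yl]zinc | Cl[Zn]c1oc2c(OC)c(OC(=O)C(C)(C)C)cc(OC(=O)C(C)(C)C)c2c(=O)c1OC | intermediate
15 | 2-iodo-3,8-dimethoxy-4-oxo-4H-chromene-5,7-diyl bis(2,2-dimethylpropanoate) | Ic1oc2c(OC)c(OC(=O)C(C)(C)C)cc(OC(=O)C(C)(C)C)c2c(=O)c1OC | intermediate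
16 | trimethylsilylacetylene | C#C[Si](C)(C)C | starting material
17 | 3,8-dimethoxy-4-oxo-2-[(trimethylsilyl)ethynyl]-4H-chromene-5,7-diyl bis(2,2-dimethylpropanoate) | C[Si](C)(C)C#Cc1oc2c(OC)c(OC(=O)C(C)(C)C)cc(OC(=O)C(C)(C)C)c2c(=O)c1OC | intermediate
18 | 2-ethynyl-3,8-dimethoxy-4-oxo-4H-chromene-5,7-diyl bis(2,2-dimethylpropanoate) | C#Cc1oc2c(OC)c(OC(=O)C(C)(C)C)cc(OC(=O)C(C)(C)C)c2c(=O)c1OC | intermediate
19 | methoxyacetone | COCC(C)=O | starting material
20 | sodium 2-methoxy-3-oxobut-1-en-1-olate (geometry not fixed) | [Na+].[O-]C=C(OC)C(C)=O | intermediate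
21 | (Z)-3,4-dimethoxybut-3-en-2-one | CO/C=C(OC)/C(C)=O | intermediate
22 | (Z)-1,2-dimethoxy-3-(trimethylsilyloxy)buta-1,3-diene | CO/C=C(OC)/C(=C)O[Si](C)(C)C | intermediate
23 | 2-[5,6-dimethoxy-4-(trimethylsilyloxy)cyclohexa-1,4-dien-1-yl]-3,8-dimethoxy-4-oxo-4H-chromene-5,7-diyl bis(2,2-dimethylpropanoate) (racemic) | COC1C(c2oc3c(OC)c(OC(=O)C(C)(C)C)cc(OC(=O)C(C)(C)C)c3c(=O)c2OC)=CCC(O[Si](C)(C)C)=C1OC | intermediate
24 | 2-[3-methoxy-4-(trimethylsilyloxy)phenyl]-3,8-dimethoxy-4-oxo-4H-chromene-5,7-diyl bis(2,2-dimethylpropanoate) | COc1cc(-c2oc3c(OC)c(OC(=O)C(C)(C)C)cc(OC(=O)C(C)(C)C)c3c(=O)c2OC)ccc1O[Si](C)(C)C | intermediate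
25 | 2-(4-hydroxy-3-methoxyphenyl)-3,8-dimethoxy-4-oxo-4H-chromene-5,7-diyl bis(2,2-dimethylpropanoate) | COc1cc(-c2oc3c(OC)c(OC(=O)C(C)(C)C)cc(OC(=O)C(C)(C)C)c3c(=O)c2OC)ccc1O | intermediate
26 | prenyl bromide (1-bromo-3-methylbut-2-ene) | CC(C)=CCBr | starting material
27 | 2-{3-methoxy-4-[(3-methylbut-2-en-1-yl)oxy]phenyl}-3,8-dimethoxy-4-oxo-4H-chromene-5,7-diyl bis(2,2-dimethylpropanoate) | COc1cc(-c2oc3c(OC)c(OC(=O)C(C)(C)C)cc(OC(=O)C(C)(C)C)c3c(=O)c2OC)ccc1OCC=C(C)C | intermediate
28 | 5,7-dihydroxy-3,8,3'-trimethoxy-4'-prenyloxyflavone | COc1cc(-c2oc3c(OC)c(O)cc(O)c3c(=O)c2OC)ccc1OCC=C(C)C | target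

## Step count and risks

Total step count: 15. Longest linear sequence: 13 (steps 1–10 and 13–15). Steps 11 and 12 form the diene branch.

**Steps most likely to fail**

**Step 13.**
- What may go wrong: the vinylogous activation of the alkyne may be too weak. The cycloaddition would then be outrun by thermal decay of the diene, by oligomerisation of the terminal enyne, or by a conjugate addition that stops before ring closure. The 2-methoxy group of the diene may also erode the regiochemical bias.
- Fallback (known chemistry, ring B brought in ready-made instead of being built): it sets out from iodide 15 and comes back at 25. Suzuki–Miyaura coupling of 15 with bought 2-methoxy-4-(4,4,5,5-tetramethyl-1,3,2-dioxaborolan-2-yl)phenol F1, under Pd(PPh3)4 and anhydrous CsF in DME at 80 °C, forms the C2–C1' bond directly. The water-free fluoride base spares the pivalates. Steps 9–12 then fall away.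

**Step 11.**
- What may go wrong: the reversible formylation may take place in part at the methyl carbon, the enolate may be methylated on carbon, and a mixture of double bond isomers may result.
- Fallback: it sets out from 19 and comes back at 20. Condensation of 19 with N,N-dimethylformamide dimethyl acetal (neat, 100 °C) is an irreversible aminomethylenation at the more acidic methoxy-bearing methylene. It gives distillable (Z)-4-(dimethylamino)-3-methoxybut-3-en-2-one F2, which can be freed from any regioisomer. Alkaline hydrolysis (1 equiv aqueous NaOH, then evaporation) turns it into the salt 20 for the O-methylation of step 11.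

**Step 5.**
- What may go wrong: aminomethylenation of the hindered, di-ortho-substituted ketone may stall. In the acid stage, the formaldehyde equivalents released from the acetals may attack the electron-rich C6 position.
- Fallback: it sets out from 9 and comes back at 11. The acetals are removed first (HCl, MeOH, 40 °C) to give 1-(2,4-dihydroxy-3,6-dimethoxyphenyl)-2-methoxyethan-1-one F3. Ring C is then closed by a Vilsmeier-type one-carbon closure (BF3·OEt2, DMF, MsCl, 70 °C), in which the boron chelate of the ortho-hydroxyketone enolises and is formylated by the activated formamide. This closure tolerates the free para phenol.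

## Further compounds

F1 | step 13 | 2-methoxy-4-(4,4,5,5-tetramethyl-1,3,2-dioxaborolan-2-yl)phenol | COc1cc(B2OC(C)(C)C(C)(C)O2)ccc1O
F2 | step 11 | (Z)-4-(dimethylamino)-3-methoxybut-3-en-2-one | CN(C)/C=C(OC)/C(C)=O
F3 | step 5 | 1-(2,4-dihydroxy-3,6-dimethoxyphenyl)-2-methoxyethan-1-one | COCC(=O)c1c(OC)cc(O)c(OC)c1O
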